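Readings and results were computed with made-up constants, and the scatter is random.

**Time of reading.** I read the flask at 15 h, later than any earlier run.

| flask | starting material | partner | second substrate | third substrate | remark | time |
|---|---|---|---|---|---|---|
| birch | 0.085 M | 0.17 M | 0.85 M | 0.17 M | run made earlier |  |
| larch | 0.34 M | 0.17 M | 0.85 M | 0.17 M | run made earlier |  |
| cedar | 0.17 M | 0.17 M | 0.85 M | 0.26 M | run made earlier |  |
| flask | 0.17 M | 0.170 M | 0.850 M | 0.170 M |  | 15 h |

| run | time / h | starting material / % | target / % |
|---|---|---|---|
| birch | 0.667 | 48.5 | 51.6 |
| birch | 1.33 | 48.6 | 50.8 |
| birch | 2.00 | 48.3 | 51.4 |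
| birch | 3.00 | 48.2 | 51.4 |
| birch | 5.00 | 48.6 | 50.9 |
| birch | 10.0 | 48.4 | 52.0 |
| larch | 0.667 | 69.2 | 30.9 |
| larch | 1.33 | 69.9 | 30.6 |
| larch | 2.00 | 69.1 | 30.5 |
| larch | 3.00 | 69.7 | 30.4 |
| larch | 5.00 | 70.1 | 30.5 |
| larch | 10.0 | 69.3 | 30.8 |
| cedar | 2.00 | 60.7 | 38.9 |
| cedar | 4.00 | 60.3 | 39.5 |
| cedar | 5.00 | 59.7 | 39.7 |
| cedar | 8.00 | 59.8 | 39.5 |
| cedar | 10.0 | 60.6 | 39.7 |

(standard deviation of a reading: 0.3 percentage points)

- what may be going on: third substrate + partner -> third product; second substrate + partner -> second product; third substrate -> decomposition product; starting material + partner -> target
- the reaction counts as stopped when no species that holds the starting material changes by six tenths of a point or more over the second half of the time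

* why nothing more happens at 15 h, or that something still does (all of the starting material has reacted / the partner has run out first / forward and back rates have come level / it is still moving)
* part of the starting material gone at 15 h
* the target standing at 15 h, as a percentage of the starting material charged

**Fast rung.** By 0.667 h the starting material in birch already stood at 48.5 %, and in larch at 69.2 %. Starting material and target together made 100 % in birch.

**Flat rung.** From there to 10.0 h, birch stayed between 48.2 % and 48.6 %, with a scatter of 0.3 percentage points. So 15 h lay on the plateau.

**Slow rung.** I could read no pace for the decomposition of the third substrate from these readings, and my reckoning carried no term for it.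

**Rival draw.** Partner is a factor in each of the three competing rates, so it cancels from their ratios. The log-fall of starting material, ln(charge/left), can therefore serve as the clock. I defined the rival draw as the partner not taken by starting material, per unit of log-fall, assuming the partner charge is used up (the limiting reagent). Birch fell 0.726 and drew 0.174 M. Larch fell 0.367 and drew 0.179 M. Their mean was 0.176 M. Cedar, with 0.26 M of third substrate, drew more, 0.206 M.

**My reckoning.** I started from the mean log-fall of those two runs, 0.546. One pass through the partner balance gave 0.558, so 42.8 % of the starting material gone in the flask, all of it as target.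

**The forecast.** It gave 42.4 % gone, 42.4 % target and the partner has run out first, slightly under my figure: “Competition for a limited partner fits instead.”

**The flask.** It gave 42.5 % gone, 42.5 % target and the partner has run out first, with partner at 0 %.

    third substrate + partner → third product (k = 0.230 M⁻¹ min⁻¹)
    second substrate + partner → second product (k = 0.110 M⁻¹ min⁻¹)
    third substrate → decomposition product (k = 4.50 × 10⁻⁵ min⁻¹)
    starting material + partner → target (k = 0.710 M⁻¹ min⁻¹)

At the start, the step to target used partner at 1.3 times the rate of the step to second product. Nearly all of the partner was gone by 0.322 h, far ahead of the reading. The flask's own rival draw came to 0.177 M. The neighbour flask with 0.10 M of starting material reached 49.8 %, and at that point its target plus rival draw called for 0.171 M of partner against a charge of 0.170 M.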